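**Direct plan and its weak points**

A direct plan would build the chain at its middle. A copper-catalysed coupling of an aryl Grignard reagent with a bromoalkene would give 1-(benzyloxy)-4-(hept-6-en-1-yl)benzene (A1). CuBr2 would brominate 1-(2,6-dimethoxyphenyl)ethan-1-one (A2) to 2-bromo-1-(2,6-dimethoxyphenyl)ethan-1-one (A3). Hydroboration of A1 with 9-BBN and alkylation of the enolate of A3 by the resulting borane would give 1-(2,6-dimethoxyphenyl)-9-[4-(benzyloxy)phenyl]nonan-1-one (A4). BCl3 would then remove one methyl group and the benzyl group of A4 to give the target.
- Weak step, the side-chain bromination of A2: the ring is a resorcinol dimethyl ether and the ketone is twisted out of conjugation and enolises slowly, so ring bromination and dibromination would compete.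
- Weak step, the borane alkylation that joins A1 and A3 to give A4: a hindered phenoxide must deprotonate a hindered bromo ketone beside a trialkylborane, self-condensation of the bromo ketone competes, and all this effort forms an ordinary CH2–CH2 bond far from the difficult part of the target.
- Weak step, the closing BCl3 cleavage of A4: the only difference between the two ring oxygens (OH against OMe) would be left to the selectivity of a deprotection on the finished skeleton, under excess Lewis acid that must also ionise the benzyl ether, so over-demethylation and Friedel–Crafts benzylation would threaten the product.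

**Retrosynthetic overview of the new route**

- Key disconnection: in ring A (the 2-hydroxy-6-methoxyphenyl ring) the two bonds at neighbouring carbons, C1–C(=O) and C2–OH, are cut together. This leads back to 3-methoxybenzyne and the free acid 9-[4-(benzyloxy)phenyl]nonanoic acid, whose carboxyl C–O bond is inserted across the aryne triple bond.
- The methoxy group beside the triple bond sends the oxygen to the far aryne carbon and the acyl group to the carbon between the two oxygens, so the OH/acyl/OMe triad arises in one operation with the two oxygens different from the start.
- The acid comes in one flask from methyl non-8-enoate and 1-(benzyloxy)-4-bromobenzene (hydroboration, B-alkyl Suzuki–Miyaura coupling, saponification); a neutral hydrogenolysis ends the route.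
- No ring is formed: ring B (the 4-hydroxyphenyl ring) is bought as the aryl bromide and ring A as the aryne precursor. The design needs no bromination of an electron-rich ketone, no enolate–borane alkylation and no late choice between two methyl ethers.

Key step: step 2

Remark: the target is achiral, so no step has to set a stereocentre.

**Route**

Step 1
Reactants: 1 methyl non-8-enoate; 2 1-(benzyloxy)-4-bromobenzene
Product: 5 9-[4-(benzyloxy)phenyl]nonanoic acid, via B-alkyl-9-BBN 3 (not isolated), via methyl ester 4 (not isolated)
Conditions: 1, 9-BBN (1.1 equiv), THF, 0 °C to rt; then 2, PdCl2(dppf) (3 mol %), 3 M aq. NaOH, THF, 65 °C; then MeOH, NaOH (excess), 60 °C; 1 M HCl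
Reagents that add atoms: sodium hydroxide, [Na+].[OH-]
Why: Anti-Markovnikov hydroboration of the terminal alkene (the ester is inert to 9-BBN), B-alkyl Suzuki–Miyaura coupling of the primary alkylborane with the aryl bromide after its oxidative addition to zerovalent palladium, and saponification of the methyl ester in the same basic medium should give the acid, which is freed from neutral boron residues by acid–base extraction; no stereocentre is formed.

Step 2
Reactants: 5 9-[4-(benzyloxy)phenyl]nonanoic acid; 6 3-methoxy-2-(trimethylsilyl)phenyl trifluoromethanesulfonate
Product: 8 9-[4-(benzyloxy)phenyl]-1-(2-hydroxy-6-methoxyphenyl)nonan-1-one, via 3-methoxybenzyne 7 (not isolated)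
Conditions: 5, 6 (1.5 equiv), CsF (4 equiv), dry THF (0.05 M), sealed tube, 125 °C; aq. NH4Cl
Reagents that add atoms: none
Why: Fluoride removes the silyl group of 6 and triflate leaves to give 3-methoxybenzyne 7; the carboxylate of 5 adds through oxygen to the aryne carbon meta to the methoxy group, the aryl anion so formed attacks its own ester carbonyl, and the strained benzoxetene alkoxide opens to the ortho-acyl phenoxide, so that the carboxyl C–O bond is in effect inserted across the triple bond. The closest known reaction type is the intermolecular C–O insertion of arynes from silylaryl triflates into carboxylic acids, which gives ortho-hydroxyaryl ketones from aromatic and aliphatic acids. No ring of the product is closed (only a transient four-membered ring by 4-exo-trig attack) and no stereocentre is formed. The step needs regioselectivity, and the methoxy group beside the triple bond secures it: its inductive pull distorts the aryne so that the nucleophile attacks the far carbon and the negative charge develops on the carbon next to C–OMe, which places OH, acyl and OMe on three neighbouring carbons exactly as in ring A. It also needs the acyl shift to outrun protonation of the aryl anion, which would stop at the simple aryl ester; the intramolecular shift should be favoured by 125 °C, aprotic THF and excess CsF. The benzyl ether keeps the ring B phenol from adding to the aryne, and the product phenoxide, hindered and tied to its ketone, should be a poor nucleophile towards a second aryne.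

Step 3
Reactants: 8 9-[4-(benzyloxy)phenyl]-1-(2-hydroxy-6-methoxyphenyl)nonan-1-one
Product: 9 1-(2-hydroxy-6-methoxyphenyl)-9-(4-hydroxyphenyl)nonan-1-one (target)
Conditions: H2 (1 atm), 10 % Pd/C (palladium on carbon), EtOAc, rt
Reagents that add atoms: none
Why: Hydrogenolysis of the aryl benzyl ether on palladium under neutral conditions should free the ring B phenol, while the methyl ether and the ketone, which is twisted out of the ring plane by its two ortho substituents and hydrogen-bonded to the ring A hydroxyl, should not be touched.

**Compound list**

1 | methyl non-8-enoate | C=CCCCCCCC(=O)OC | starting material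
2 | 1-(benzyloxy)-4-bromobenzene | Brc1ccc(OCc2ccccc2)cc1 | starting material
3 | methyl 9-(9-borabicyclo[3.3.1]nonan-9-yl)nonanoate | COC(=O)CCCCCCCCB1C2CCCC1CCC2 | intermediate
4 | methyl 9-[4-(benzyloxy)phenyl]nonanoate | COC(=O)CCCCCCCCc1ccc(OCc2ccccc2)cc1 | intermediate
5 | 9-[4-(benzyloxy)phenyl]nonanoic acid | OC(=O)CCCCCCCCc1ccc(OCc2ccccc2)cc1 | intermediate
6 | 3-methoxy-2-(trimethylsilyl)phenyl trifluoromethanesulfonate | COc1cccc(OS(=O)(=O)C(F)(F)F)c1[Si](C)(C)C | starting material
7 | 3-methoxybenzyne (1-methoxy-2,3-didehydrobenzene) | COC1=CC=CC#C1 | intermediate
8 | 9-[4-(benzyloxy)phenyl]-1-(2-hydroxy-6-methoxyphenyl)nonan-1-one | COc1cccc(O)c1C(=O)CCCCCCCCc1ccc(OCc2ccccc2)cc1 | intermediate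
9 | 1-(2-hydroxy-6-methoxyphenyl)-9-(4-hydroxyphenyl)nonan-1-one | COc1cccc(O)c1C(=O)CCCCCCCCc1ccc(O)cc1 | target

**Step count and risks**

Total step count: 3. Longest linear sequence: 3 steps (1 to 5 to 8 to 9).

Steps most likely to fail, riskiest first:

1. Step 2 (aryne insertion). The aryl anion may be protonated before the acyl shift, so that the reaction stops at the aryl ester; the product phenoxide may be arylated by excess aryne; the addition may be less regioselective than expected. The fallback sets out from the methyl ester 4, isolated by leaving out the saponification of step 1, and builds the same aryl–acyl bond by directed ortho-metalation. Ester 4 would be converted with MeNH(OMe)·HCl and i-PrMgCl (THF, −20 °C) into N-methoxy-N-methyl-9-[4-(benzyloxy)phenyl]nonanamide F1. 1-Methoxy-3-(methoxymethoxy)benzene F2 would be lithiated between its two oxygens (n-BuLi, THF, 0 °C) to [2-methoxy-6-(methoxymethoxy)phenyl]lithium F3, which would add once to the amide to give 9-[4-(benzyloxy)phenyl]-1-[2-methoxy-6-(methoxymethoxy)phenyl]nonan-1-one F4. HCl in MeOH would remove the methoxymethyl group, and the fallback comes back to the route at 8.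

2. Step 1 (hydroboration, coupling, saponification in one flask). The alkylborane may transmetalate slowly in hot aqueous base and be lost by protodeboronation or β-hydride elimination, and the ester may hydrolyse incompletely. The fallback sets out from 2 and forms the aryl–CH2 bond by substitution at a primary bromide, with no ester stage. Compound 2 and Mg (THF, reflux) would give [4-(benzyloxy)phenyl]magnesium bromide F5. 9-Bromononanoic acid F6 would first be turned into its magnesium carboxylate with one equivalent of t-BuMgCl and then coupled with the Grignard reagent under Li2CuCl4 (3 mol %), THF, −20 °C to rt. Work-up with 1 M HCl brings the fallback back to the route at 5.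

3. Step 3 (hydrogenolysis). The aryl ketone may be reduced to the benzylic alcohol or methylene compound while the benzyl ether is cleaved. The fallback sets out from 1 and carries the ring B phenol as a methoxymethyl ether, so that no reduction is run beside the ketone. 1-Bromo-4-(methoxymethoxy)benzene F7 would take the place of 2 under the conditions of step 1, giving through 3 methyl 9-[4-(methoxymethoxy)phenyl]nonanoate F8 (not isolated) and, after acidification to pH 4 only, 9-[4-(methoxymethoxy)phenyl]nonanoic acid F9. The conditions of step 2 with 6 would give 1-(2-hydroxy-6-methoxyphenyl)-9-[4-(methoxymethoxy)phenyl]nonan-1-one F10. HCl in MeOH at rt would free the phenol, and the fallback comes back to the route at 9.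

**Further compounds**

F1 | step 2 | N-methoxy-N-methyl-9-[4-(benzyloxy)phenyl]nonanamide | CON(C)C(=O)CCCCCCCCc1ccc(OCc2ccccc2)cc1
F2 | step 2 | 1-methoxy-3-(methoxymethoxy)benzene | COCOc1cccc(OC)c1
F3 | step 2 | [2-methoxy-6-(methoxymethoxy)phenyl]lithium | [Li]c1c(OC)cccc1OCOC
F4 | step 2 | 9-[4-(benzyloxy)phenyl]-1-[2-methoxy-6-(methoxymethoxy)phenyl]nonan-1-one | COCOc1cccc(OC)c1C(=O)CCCCCCCCc1ccc(OCc2ccccc2)cc1
F5 | step 1 | [4-(benzyloxy)phenyl]magnesium bromide | Br[Mg]c1ccc(OCc2ccccc2)cc1
F6 | step 1 | 9-bromononanoic acid | OC(=O)CCCCCCCCBr
F7 | step 3 | 1-bromo-4-(methoxymethoxy)benzene | COCOc1ccc(Br)cc1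
F8 | step 3 | methyl 9-[4-(methoxymethoxy)phenyl]nonanoate | COC(=O)CCCCCCCCc1ccc(OCOC)cc1
F9 | step 3 | 9-[4-(methoxymethoxy)phenyl]nonanoic acid | OC(=O)CCCCCCCCc1ccc(OCOC)cc1
F10 | step 3 | 1-(2-hydroxy-6-methoxyphenyl)-9-[4-(methoxymethoxy)phenyl]nonan-1-one | COCOc1ccc(CCCCCCCCC(=O)c2c(O)cccc2OC)cc1
A1 | direct plan | 1-(benzyloxy)-4-(hept-6-en-1-yl)benzene | C=CCCCCCc1ccc(OCc2ccccc2)cc1
A2 | direct plan | 1-(2,6-dimethoxyphenyl)ethan-1-one | CC(=O)c1c(OC)cccc1OC
A3 | direct plan | 2-bromo-1-(2,6-dimethoxyphenyl)ethan-1-one | O=C(CBr)c1c(OC)cccc1OC
A4 | direct plan | 1-(2,6-dimethoxyphenyl)-9-[4-(benzyloxy)phenyl]nonan-1-one | COc1cccc(OC)c1C(=O)CCCCCCCCc1ccc(OCc2ccccc2)cc1
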